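**Plan**

- Numbering as in germacranolides: C1=C10 enoate, C4–Me, C6–O (lactone), C7 ring fusion, C8–OAng, C11/C12/C13 = lactone α‑carbon/carbonyl/exocyclic CH2. Retrosynthetic cuts, in order: C11=C13 (decarboxylative methylenation), C1=C10 (ring‑closing metathesis), lactone O–C6 (strain‑release isomerisation of a cyclopropane C6–C7–C11 carrying two carboxyls on C11), C8–O (Mitsunobu), C8–C9 (Barbier), C6–C11/C7–C11 (organocatalytic cyclopropanation), C6=C7 (Wittig).
- Forward: (S)‑citronellal → C1–C8 enal → trans‑cyclopropane‑1,1‑diester aldehyde → C8–C9 allylation and angelate → γ‑lactone by opening of the cyclopropane → ten‑membered ring → exocyclic methylene.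
- Stereochemistry: C4 from (S)‑citronellal; C6 and C7 from the (S)‑diphenylprolinol silyl ether catalyst; C8 by substrate‑controlled Barbier addition followed by Mitsunobu inversion; the C6–O configuration by double inversion (net retention) in the key step; C1=C10 geometry from the ring closure; angelate geometry from angelic acid.
- Enabling feature: in the lactone ring O–C6–C7–C11–C12, C6 and C11 are 1,3‑related through C7 and C11 is the α‑carbon of an acrylate. C6–C11 can therefore be the third bond of an acceptor‑activated cyclopropane, whose second carboxyl on C11 later leaves as CO2 when C13 is put in.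

Key step: step 7

Remark on the chemistry: the zinc Barbier addition in step 5 is assumed to follow the bisected s‑trans model of cis‑substituted cyclopropanecarbaldehydes (attack anti to the cis ester), so that 11 is the (1S)‑carbinol and inversion at C8 is required.

**Route**

Step 1
Reactants: 1 (S)‑citronellal; 2 ethylene
Product: 3 (3S)‑3‑methylhept‑6‑enal
Conditions: second‑generation Hoveyda–Grubbs catalyst (1 mol%), ethylene (8 bar), toluene, 50 °C
Reagents that add atoms: ethylene (2), C=C
Why: Ethenolysis (cross‑metathesis with ethylene) should cleave the electron‑rich trisubstituted alkene under ethylene pressure with loss of isobutene, while the aldehyde and the non‑allylic C4 stereocentre are untouched.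

Step 2
Reactants: 3 (3S)‑3‑methylhept‑6‑enal; 4 (triphenylphosphoranylidene)acetaldehyde
Product: 5 (2E,5S)‑5‑methylnona‑2,8‑dienal
Conditions: toluene, 80 °C
Reagents that add atoms: (triphenylphosphoranylidene)acetaldehyde (4), O=CC=P(c1ccccc1)(c1ccccc1)c1ccccc1
Why: Wittig reaction of the formyl‑stabilised ylide with the unhindered aldehyde should give the (E)‑enal, whose new C6=C7 bond is the future cyclopropane edge.

Step 3
Reactants: 6 di‑tert‑butyl malonate; 7 N‑bromosuccinimide
Product: 8 di‑tert‑butyl 2‑bromomalonate
Conditions: NaH, THF, 0 °C; then NBS, −78 °C → 0 °C; H2O work‑up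
Reagents that add atoms: N‑bromosuccinimide (7), O=C1CCC(=O)N1Br
Why: Bromination of the sodium malonate enolate with N‑bromosuccinimide at low temperature should stop at the monobromide needed as Michael donor and alkylating agent.

Step 4
Reactants: 5 (2E,5S)‑5‑methylnona‑2,8‑dienal; 8 di‑tert‑butyl 2‑bromomalonate
Product: 9 di‑tert‑butyl (2R,3R)‑2‑formyl‑3‑[(2S)‑2‑methylhex‑5‑en‑1‑yl]cyclopropane‑1,1‑dicarboxylate
Conditions: (S)‑α,α‑diphenylprolinol trimethylsilyl ether (20 mol%), 2,6‑lutidine (1.2 equiv), CH2Cl2, 0 °C → rt
Reagents that add atoms: di‑tert‑butyl 2‑bromomalonate (8), CC(C)(C)OC(=O)C(Br)C(=O)OC(C)(C)C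
Why: Iminium/enamine organocatalysis (Michael‑initiated ring closure): the bromomalonate adds to C6 of the (E)‑iminium ion on the face away from the diphenyl(silyloxy)methyl group and the enamine then displaces bromide 3‑exo‑tet, which sets C6 and C7 under catalyst control and places C5 and C8 trans.

Step 5
Reactants: 9 cyclopropane aldehyde; 10 methyl 2‑(bromomethyl)acrylate
Product: 11 di‑tert‑butyl (2R,3R)‑2‑[(1S)‑1‑hydroxy‑3‑(methoxycarbonyl)but‑3‑en‑1‑yl]‑3‑[(2S)‑2‑methylhex‑5‑en‑1‑yl]cyclopropane‑1,1‑dicarboxylate
Conditions: Zn dust, THF/sat. aq. NH4Cl, 0 °C → rt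
Reagents that add atoms: methyl 2‑(bromomethyl)acrylate (10), C=C(CBr)C(=O)OC
Why: Zinc Barbier 2‑(alkoxycarbonyl)allylation: the allylzinc reagent should add to the bisected s‑trans conformer of the cyclopropanecarbaldehyde on the face away from the cis tert‑butyl ester on C11, giving the (1S)‑carbinol (C8 epimeric to the target), and the bulky tert‑butyl esters should keep the new hydroxyl from lactonising.

Step 6
Reactants: 11 (1S)‑carbinol; 12 angelic acid [(2Z)‑2‑methylbut‑2‑enoic acid]
Product: 13 di‑tert‑butyl (2R,3R)‑2‑[(1R)‑1‑(angeloyloxy)‑3‑(methoxycarbonyl)but‑3‑en‑1‑yl]‑3‑[(2S)‑2‑methylhex‑5‑en‑1‑yl]cyclopropane‑1,1‑dicarboxylate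
Conditions: PPh3, DIAD, toluene, 0 °C → rt
Reagents that add atoms: angelic acid (12), C/C=C(/C)C(=O)O
Why: Mitsunobu esterification: angelate displaces the alkoxyphosphonium at C8 by SN2 with inversion to the configuration of the target, the geminal diester on the ring disfavouring ionisation of the cyclopropylcarbinyl centre, and the acid is never activated at its carbonyl so the (Z)‑geometry should survive.

Step 7
Reactants: 13 angelate cyclopropane diester
Product: 16 (3R,4S,5R)‑4‑[(1R)‑1‑(angeloyloxy)‑3‑(methoxycarbonyl)but‑3‑en‑1‑yl]‑5‑[(2S)‑2‑methylhex‑5‑en‑1‑yl]‑2‑oxotetrahydrofuran‑3‑carboxylic acid (C3 epimerisable), via cyclopropane‑1,1‑dicarboxylic acid 14 (not isolated), via C6‑iodo malonic acid 15 (not isolated)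
Conditions: TFA/CH2Cl2 (1:4), 0 °C → rt; evaporate; then LiI (0.3 equiv), MeCN, 60 °C
Reagents that add atoms: none
Why: Proposed new method: after acidolysis of both tert‑butyl esters, iodide (assisted by Li+ and by the internal O–H···O=C hydrogen bond of the geminal diacid) should attack C6 from the side opposite C11 and break the strained C6–C11 bond; the malonate enolate so formed tautomerises at once to the hydrogen‑malonate carboxylate, whose oxygen displaces iodide at C6 with a second inversion, releasing about 27 kcal/mol of ring strain and returning the iodide. The closest known reaction types are the MgI2‑mediated iodide opening of cyclopropane‑1,1‑diesters, the nucleophile‑catalysed Cloke–Wilson rearrangement of acyl cyclopropanes to dihydrofurans and the hydrogen‑halide‑mediated conversion of cyclopropane‑1,1‑dicarboxylic acid into 2‑oxotetrahydrofuran‑3‑carboxylic acid; what has not been shown is the iodide‑catalysed, stereoretentive version on a 2,3‑dialkyl cyclopropane. The lactone ring closes 5‑exo‑tet by O–C6 bond formation. C6 is the only new stereocentre and is fixed by double inversion (net retention), so the trans relation of C5 and C8 on the cyclopropane, set by the organocatalyst, becomes the trans 6,7 ring fusion; C11 stays epimerisable and is destroyed in step 9. The step needs attack at C6 and not at C7, which the branching and the electron‑withdrawing acyloxy group at C8 next to C7 should secure, and it needs lactonisation to outrun iodide exchange at C6, which the intramolecular five‑ring closure and the substoichiometric iodide should secure; since no free HI builds up, the angelate, the acrylate and the vinyl group should stay untouched.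

Step 8
Reactants: 16 α‑carboxy trans‑lactone
Product: 17 (1(10)E,4S,6R,7S,8R)‑8‑(angeloyloxy)‑11‑carboxy‑14‑methoxy‑14‑oxogermacr‑1(10)‑en‑12,6‑olide (ten‑membered ring; C11 drawn trans to C8 and epimerisable)
Conditions: second‑generation Hoveyda–Grubbs catalyst (15 mol%), 1,4‑benzoquinone (30 mol%), 1,2‑dichloroethane (1 mM), 60 °C
Reagents that add atoms: none
Why: Ring‑closing metathesis should start at the monosubstituted C1 vinyl group and close onto the 1,1‑disubstituted acrylate; the trans‑lactone holds C5 and C8 gauche, and the ring‑cis enoate (CIP E, ester trans to C2) is both the less strained and the thermodynamically preferred geometry.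

Step 9
Reactants: 17 macrocyclic α‑carboxy lactone; 18 formaldehyde (used as paraformaldehyde)
Product: 19 CNP0510087.1, (1(10)E,4S,6R,7S,8R)‑8‑(angeloyloxy)‑14‑methoxy‑14‑oxogermacra‑1(10),11(13)‑dien‑12,6‑olide
Conditions: (CH2O)n, Et2NH, THF, 65 °C
Reagents that add atoms: formaldehyde (18), C=O
Why: Decarboxylative methylenation: Mannich reaction of the malonic half‑acid at C11 with formaldehyde and Et2NH followed by loss of CO2 and amine should give the α‑methylene lactone, removing the helper carboxyl without creating a stereocentre.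

**Compound list**

1 | (S)‑citronellal, (3S)‑3,7‑dimethyloct‑6‑enal | O=CC[C@@H](C)CCC=C(C)C | starting material
2 | ethylene | C=C | starting material
3 | (3S)‑3‑methylhept‑6‑enal | O=CC[C@@H](C)CCC=C | intermediate
4 | (triphenylphosphoranylidene)acetaldehyde | O=CC=P(c1ccccc1)(c1ccccc1)c1ccccc1 | starting material
5 | (2E,5S)‑5‑methylnona‑2,8‑dienal | O=C/C=C/C[C@@H](C)CCC=C | intermediate
6 | di‑tert‑butyl malonate | CC(C)(C)OC(=O)CC(=O)OC(C)(C)C | starting material
7 | N‑bromosuccinimide | O=C1CCC(=O)N1Br | starting material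
8 | di‑tert‑butyl 2‑bromomalonate | CC(C)(C)OC(=O)C(Br)C(=O)OC(C)(C)C | intermediate
9 | di‑tert‑butyl (2R,3R)‑2‑formyl‑3‑[(2S)‑2‑methylhex‑5‑en‑1‑yl]cyclopropane‑1,1‑dicarboxylate | O=C[C@@H]1[C@@H](C[C@@H](C)CCC=C)C1(C(=O)OC(C)(C)C)C(=O)OC(C)(C)C | intermediate
10 | methyl 2‑(bromomethyl)acrylate | C=C(CBr)C(=O)OC | starting material
11 | di‑tert‑butyl (2R,3R)‑2‑[(1S)‑1‑hydroxy‑3‑(methoxycarbonyl)but‑3‑en‑1‑yl]‑3‑[(2S)‑2‑methylhex‑5‑en‑1‑yl]cyclopropane‑1,1‑dicarboxylate | C=C(C(=O)OC)C[C@H](O)[C@@H]1[C@@H](C[C@@H](C)CCC=C)C1(C(=O)OC(C)(C)C)C(=O)OC(C)(C)C | intermediate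
12 | angelic acid, (2Z)‑2‑methylbut‑2‑enoic acid | C/C=C(/C)C(=O)O | starting material
13 | di‑tert‑butyl (2R,3R)‑2‑[(1R)‑1‑(angeloyloxy)‑3‑(methoxycarbonyl)but‑3‑en‑1‑yl]‑3‑[(2S)‑2‑methylhex‑5‑en‑1‑yl]cyclopropane‑1,1‑dicarboxylate | C=C(C(=O)OC)C[C@@H](OC(=O)/C(C)=C\C)[C@@H]1[C@@H](C[C@@H](C)CCC=C)C1(C(=O)OC(C)(C)C)C(=O)OC(C)(C)C | intermediate
14 | the cyclopropane‑1,1‑dicarboxylic acid corresponding to 13 | C=C(C(=O)OC)C[C@@H](OC(=O)/C(C)=C\C)[C@@H]1[C@@H](C[C@@H](C)CCC=C)C1(C(=O)O)C(=O)O | intermediate
15 | ring‑opened malonic acid with iodide at C6 (C6 inverted; formed as its lithium carboxylate, drawn as the free acid) | C=C(C(=O)OC)C[C@@H](OC(=O)/C(C)=C\C)[C@H]([C@@H](I)C[C@@H](C)CCC=C)C(C(=O)O)C(=O)O | intermediate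
16 | (3R,4S,5R)‑4‑[(1R)‑1‑(angeloyloxy)‑3‑(methoxycarbonyl)but‑3‑en‑1‑yl]‑5‑[(2S)‑2‑methylhex‑5‑en‑1‑yl]‑2‑oxotetrahydrofuran‑3‑carboxylic acid (4,5‑trans; C3 drawn trans to the C4 substituent, epimerisable) | OC(=O)[C@@H]1C(=O)O[C@H](C[C@@H](C)CCC=C)[C@H]1[C@H](OC(=O)/C(C)=C\C)CC(=C)C(=O)OC | intermediate
17 | ten‑membered α‑carboxy lactone, (1(10)E,4S,6R,7S,8R)‑8‑(angeloyloxy)‑11‑carboxy‑14‑methoxy‑14‑oxogermacr‑1(10)‑en‑12,6‑olide | OC(=O)[C@@H]1C(=O)O[C@@H]2C[C@@H](C)CC/C=C(/C(=O)OC)C[C@@H](OC(=O)/C(C)=C\C)[C@@H]12 | intermediate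
18 | formaldehyde (as paraformaldehyde) | C=O | starting material
19 | CNP0510087.1, (1(10)E,4S,6R,7S,8R)‑8‑(angeloyloxy)‑14‑methoxy‑14‑oxogermacra‑1(10),11(13)‑dien‑12,6‑olide | C=C1C(=O)O[C@@H]2C[C@@H](C)CC/C=C(/C(=O)OC)C[C@@H](OC(=O)/C(C)=C\C)[C@@H]12 | target

**Totals**

Total step count: 9. Longest linear sequence: 8 (steps 1, 2, 4, 5, 6, 7, 8, 9).

**Steps most likely to fail**

1. Step 7 (proposed new method). The iodide opening at the secondary cyclopropane carbon C6 may be too slow, or iodide exchange or elimination at C6 may erode the stereochemical relay before the lactone closes. The fallback uses known reaction types in discrete steps and sets out from 13. Stoichiometric MgI2 with AcOH in THF (iodide opening of a cyclopropane‑1,1‑diester with protonation of the magnesium enolate) should give the ring‑opened di‑tert‑butyl γ‑iodomalonate F1. AgOTf with 2,6‑lutidine in CH2Cl2 (silver‑assisted lactonisation through the neighbouring tert‑butyl ester carbonyl, second inversion at C6, loss of isobutene) should give the lactone tert‑butyl ester F2. TFA in CH2Cl2 then frees the acid, and the fallback comes back to the route at 16.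

2. Step 8. Cross‑metathesis oligomerisation may compete with closure of the ten‑membered ring, and the malonic half‑acid may decarboxylate during prolonged heating. The fallback sets out from 16 and moves the ring closure behind the methylenation. Treatment of 16 with (CH2O)n and Et2NH should give the acyclic α‑methylene lactone triene F3, which carries no heat‑sensitive acid and can be cyclised with the same ruthenium catalyst in toluene at up to 110 °C. The bridgehead‑alkene alternative through the lactone methylene is disfavoured, so this should give the target directly, and the fallback comes back at 19.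

3. Step 6. The cis tert‑butyl ester carbonyl may attack the activated C8 (lactone formation with loss of isobutene), elimination towards C9 may occur, or conversion may be low at the hindered cyclopropyl carbinol; a less face‑selective step 5 would have the same effect on the C8 configuration. The fallback sets out from 11 and replaces SN2 inversion by reagent‑controlled reduction. Dess–Martin periodinane oxidation should give the cyclopropyl ketone F4. Reduction with catecholborane and the (S)‑2‑methyl‑CBS‑oxazaborolidine should give the (1R)‑alcohol F5. Esterification of F5 with angelic acid through the 2,4,6‑trichlorobenzoyl mixed anhydride (Et3N, then DMAP, toluene) proceeds with retention, and the fallback comes back at 13.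

**Further compounds**

F1 | step 7 | di‑tert‑butyl γ‑iodomalonate from opening of 13 at C6 (C6 inverted) | C=C(C(=O)OC)C[C@@H](OC(=O)/C(C)=C\C)[C@H]([C@@H](I)C[C@@H](C)CCC=C)C(C(=O)OC(C)(C)C)C(=O)OC(C)(C)C
F2 | step 7 | tert‑butyl ester of lactone acid 16 | CC(C)(C)OC(=O)[C@@H]1C(=O)O[C@H](C[C@@H](C)CCC=C)[C@H]1[C@H](OC(=O)/C(C)=C\C)CC(=C)C(=O)OC
F3 | step 8 | acyclic α‑methylene trans‑lactone triene | C=C1C(=O)O[C@H](C[C@@H](C)CCC=C)[C@H]1[C@H](OC(=O)/C(C)=C\C)CC(=C)C(=O)OC
F4 | step 6 | cyclopropyl ketone from oxidation of 11 | C=C(C(=O)OC)CC(=O)[C@@H]1[C@@H](C[C@@H](C)CCC=C)C1(C(=O)OC(C)(C)C)C(=O)OC(C)(C)C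
F5 | step 6 | (1R)‑carbinol, C8 epimer of 11 | C=C(C(=O)OC)C[C@@H](O)[C@@H]1[C@@H](C[C@@H](C)CCC=C)C1(C(=O)OC(C)(C)C)C(=O)OC(C)(C)C
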